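The data stem from a simulated flask from invented constants.

Read the gamma flask at 6.0 h, and start from what the runs so far allow you to say about that hour.

| flask | electrophile | free base | protonated nucleophile | remark | time |
|---|---|---|---|---|---|
| gamma | 0.80 M | 1.6 M | 0.76 M | the very flask that is asked about, followed so far |  |
| epsilon | 1.6 M | 1.6 M | 0.76 M | run made earlier |  |
| flask | 0.80 M | 1.60 M | 0.760 M |  | 6.0 h |

| run | time / h | electrophile / % | target / % |
|---|---|---|---|
| gamma | 0.167 | 18.1 | 52.7 |
| gamma | 0.500 | 10.6 | 44.0 |
| gamma | 0.833 | 8.3 | 43.4 |
| gamma | 1.33 | 7.3 | 43.9 |
| gamma | 2.00 | 6.0 | 44.6 |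
| gamma | 2.50 | 6.3 | 44.7 |
| epsilon | 0.500 | 52.5 | 22.8 |
| epsilon | 0.833 | 52.5 | 22.5 |
| epsilon | 1.33 | 52.1 | 22.2 |
| epsilon | 2.00 | 52.5 | 22.8 |
| epsilon | 4.00 | 52.6 | 22.6 |
| epsilon | 6.00 | 52.9 | 22.2 |

(readings scatter by 0.3 percentage points)

- the numbers in the tables scatter by 0.3 percentage points (one standard deviation)
- the earlier runs do not show how much of nucleophile is bound; that part of a forecast is a guess

- part of the electrophile that has reacted at 6.0 h
- share of the unused nucleophile that is free and not bound as protonated nucleophile, at 6.0 h

1. The epsilon flask gives the rule: at 0.500 h it already shows 52.5% electrophile and stays there, so 0.760 M has reacted, which matches the 0.76 M of protonated nucleophile charged. You may therefore take protonated nucleophile as the limiting reagent, with the free base releasing nucleophile from it and each electrophile taking one nucleophile. The ceiling, the charge of protonated nucleophile divided by the charge of electrophile, is 95.0% for the gamma flask.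

2. By its first reading, at 0.167 h, the gamma flask is already down to 18.1% electrophile, with target at 52.7%.

3. In the middle of the gamma run, at 0.500 h, electrophile reads 10.6% while target has dropped to 44.0%, so target is passing into something these readings do not show.

4. Late in the gamma run, electrophile reads 6.0% at 2.00 h, and the ceiling leaves 5.00%. My own reckoning therefore puts the reacted part between about 94.0%, a figure that carries the scatter of 0.3 percentage points of the reading, and the ceiling, and I can read nothing about the free share from these runs.

5. The forecast gives 94.8% reacted (range 94% to 95.2%) and 40% free (range 15% to 75%), on this ground: “So nucleophile is limiting”.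

    electrophile + nucleophile → acid set free + target (k = 1.50 M⁻¹ min⁻¹)
    nucleophile + acid set free ⇌ protonated nucleophile, settled at all times (K = 29.0 M⁻¹)
    acid set free + free base ⇌ salt of the base, settled at all times (K = 68.0 M⁻¹)
    nucleophile + target → over-reaction product (k = 0.0100 M⁻¹ min⁻¹)
    target ⇌ isomer of the product (K = 1.10, k = 0.0750 min⁻¹)

The gamma flask gives 94.2% reacted at 6.0 h, with 24.4% of the unused nucleophile free, so the forecast's reacted part is within tolerance and its free share is 16 points too high. The reacted part stands 0.80 points under the ceiling, and the over-reaction product then stands at 0.843% of the electrophile charged. With 0.46 M of protonated nucleophile and the other charges unchanged, the ceiling becomes 57.5%, and that neighbour flask reaches 57.3%.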